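The dihydropyran ring (O1, C2–C6) is simplified by deleting O1: C2, C3, C4, C5 and the ester carbon on C5 then form a cyclopentanone that carries the C2–C3–C4 stereotriad all-trans. The key step sets up this triad in one operation on an enantiopure 4-substituted cyclopent-2-enone whose only stereocentre (future C4) bears the methyl acetate arm: a silylmethyl copper reagent (masked CH2OH) adds to the β-carbon (future C3) and the enolate is methylated at the α-carbon (future C2). Baeyer–Villiger insertion of O1, formylation and Korte rearrangement rebuild the pyran; benzyl ethers on all three hydroxyls allow a single neutral hydrogenolysis at the end.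

Key step: step 5

Remark: "future" positions use the pyran numbering of the target (O1, C2 methyl, C3 hydroxymethyl, C4 acetate arm, C5 ester-bearing carbon, C6); the formyl lactone 17 is written as its hydroxymethylene tautomer, whose double-bond geometry is lost in step 10.

Step 1
Reactants: 1 (1S,4R)-cis-4-acetoxy-2-cyclopenten-1-ol; 2 dimethyl malonate
Product: 4 dimethyl 2-[(1R,4S)-4-hydroxycyclopent-2-en-1-yl]propanedioate, via sodium dimethyl malonate 3 (not isolated)
Conditions: NaH, THF, 0 °C; then 1, Pd(PPh3)4 (zerovalent palladium, cat.), PPh3, THF, 50 °C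
Reagents that add atoms: none
Why: Tsuji–Trost allylic alkylation, in which ionisation of the acetate by zerovalent palladium and attack of the soft malonate 3 both proceed with inversion, so the malonyl group should replace the acetate with net retention at the allyl terminus remote from the hydroxyl, fixing the future C4 stereocentre cis to the OH.

Step 2
Reactants: 4 dimethyl 2-[(1R,4S)-4-hydroxycyclopent-2-en-1-yl]propanedioate
Product: 5 methyl 2-[(1S,4S)-4-hydroxycyclopent-2-en-1-yl]acetate
Conditions: LiCl, H2O, DMSO, 140 °C
Reagents that add atoms: none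
Why: Krapcho dealkoxycarbonylation, in which chloride demethylates one malonate ester and the carboxylate loses CO2 to leave the acetate arm; neither ring stereocentre is α to a carbonyl, so both should be untouched.

Step 3
Reactants: 5 methyl 2-[(1S,4S)-4-hydroxycyclopent-2-en-1-yl]acetate
Product: 6 methyl 2-[(1S)-4-oxocyclopent-2-en-1-yl]acetate
Conditions: MnO2 (activated), CH2Cl2, rt
Reagents that add atoms: none
Why: Allylic alcohol oxidation with MnO2 is chemoselective and neutral, which avoids the base-mediated double-bond migration that would erase the remaining stereocentre.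

Step 4
Reactants: 7 (chloromethyl)dimethylphenylsilane
Product: 8 [(dimethylphenylsilyl)methyl]magnesium chloride
Conditions: Mg turnings, BrCH2CH2Br (cat.), THF, reflux, then rt
Reagents that add atoms: magnesium, [Mg]
Why: Grignard formation by magnesium insertion into a primary α-silyl alkyl chloride is routine and gives a stable THF solution that is used directly.

Step 5
Reactants: 6 methyl 2-[(1S)-4-oxocyclopent-2-en-1-yl]acetate; 8 [(dimethylphenylsilyl)methyl]magnesium chloride; 9 iodomethane
Product: 11 methyl 2-[(1S,2S,3R)-2-[(dimethylphenylsilyl)methyl]-3-methyl-4-oxocyclopentyl]acetate, via chloromagnesium enolate 10 (not isolated)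
Conditions: CuBr·SMe2 (monovalent copper, cat.), THF, −78 °C; then 9 (excess), DMPU, −78 → 0 °C
Reagents that add atoms: none
Why: Transmetalation of 8 onto CuBr·SMe2 gives a silylmethylcuprate that complexes the enone on the face opposite the acetate arm, adds oxidatively at the β-carbon to a trivalent-copper enolate and reductively eliminates, forming the future C3–CH2 bond and the regiodefined enolate 10, which then attacks 9 in an SN2 reaction accelerated by DMPU to form the future C2–CH3 bond. The closest known reaction type is the copper-catalysed conjugate addition of Grignard reagents to 4-substituted cyclopent-2-enones with in-situ enolate alkylation (three-component coupling). No ring is closed. The stereocentre at the β-carbon (future C3) is controlled by the single stereocentre of 6, whose arm shields one face so that the silylmethyl group should enter trans to it. The stereocentre at the α-carbon (future C2) is controlled by the newly installed neighbour, the methyl entering trans to it, and this all-trans arrangement is also the thermodynamic one because that carbon is epimerisable. The step needs 1,4- rather than 1,2-addition and no attack on the ester, which the soft copper reagent at −78 °C secures, and C-methylation at the original enolate carbon before proton transfer, which the excess of a small electrophile and the polar cosolvent secure.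

Step 6
Reactants: 11 methyl 2-[(1S,2S,3R)-2-[(dimethylphenylsilyl)methyl]-3-methyl-4-oxocyclopentyl]acetate
Product: 13 methyl 2-[(1S,2S,3R)-2-(hydroxymethyl)-3-methyl-4-oxocyclopentyl]acetate, via fluorosilane 12 (not isolated)
Conditions: HBF4·OEt2, CH2Cl2, 0 °C → rt; then 30% H2O2, KF, KHCO3, THF/MeOH, rt
Reagents that add atoms: hydrogen peroxide, OO
Why: Tamao–Fleming oxidation, in which ipso-protodesilylation of the phenyl group gives fluorosilane 12 and buffered peroxide then converts its C–Si bond into C–OH, conditions that tolerate a ketone and a methyl ester, while lactonisation onto the arm would require a strained trans-fused 6/5 lactone.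

Step 7
Reactants: 13 methyl 2-[(1S,2S,3R)-2-(hydroxymethyl)-3-methyl-4-oxocyclopentyl]acetate
Product: 14 methyl 2-[(1S,2S,3R)-2-[(benzyloxy)methyl]-3-methyl-4-oxocyclopentyl]acetate
Conditions: BnOC(=NH)CCl3, TfOH (cat.), CH2Cl2/cyclohexane, 0 °C → rt
Reagents that add atoms: benzyl 2,2,2-trichloroacetimidate, N=C(OCc1ccccc1)C(Cl)(Cl)Cl
Why: Acid-catalysed O-benzylation with the trichloroacetimidate avoids base at the enolisable ketone, and the benzyl ether is chosen because it withstands peracid, amide base and the acidic methanol of step 10 (where a silyl ether would be at risk) yet leaves under neutral conditions at the end.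

Step 8
Reactants: 14 methyl 2-[(1S,2S,3R)-2-[(benzyloxy)methyl]-3-methyl-4-oxocyclopentyl]acetate
Product: 15 methyl 2-[(2R,3R,4R)-3-[(benzyloxy)methyl]-2-methyl-6-oxooxan-4-yl]acetate
Conditions: mCPBA, NaHCO3, CH2Cl2, 0 °C → rt
Reagents that add atoms: 3-chloroperoxybenzoic acid (mCPBA), OOC(=O)c1cccc(Cl)c1
Why: Baeyer–Villiger oxidation, in which the more substituted α-carbon (future C2, the CH–CH3) migrates in the Criegee intermediate in preference to the CH2 and with retention, giving the δ-lactone whose ring oxygen is the future O1; ether and ester are inert to buffered peracid.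

Step 9
Reactants: 15 methyl 2-[(2R,3R,4R)-3-[(benzyloxy)methyl]-2-methyl-6-oxooxan-4-yl]acetate
Product: 17 methyl 2-[(2R,3R,4S)-3-[(benzyloxy)methyl]-5-(hydroxymethylidene)-2-methyl-6-oxooxan-4-yl]acetate, via lithium lactone enolate 16 (not isolated)
Conditions: LiN(i-Pr)2 (LDA), THF, −78 °C; then HCO2CH2CF3, −78 °C; AcOH quench
Reagents that add atoms: 2,2,2-trifluoroethyl formate, O=COCC(F)(F)F
Why: Crossed Claisen formylation, in which the lactone α-CH2 (future C5) is clearly more acidic than the α-CH2 of the acyclic methyl ester, so the amide base should enolise it selectively to 16, and the reactive formate traps this enolate while releasing only weakly nucleophilic trifluoroethoxide, so that neither the lactone nor the arm ester is exchanged and the two acetate arms on C4 stay distinct.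

Step 10
Reactants: 17 methyl 2-[(2R,3R,4S)-3-[(benzyloxy)methyl]-5-(hydroxymethylidene)-2-methyl-6-oxooxan-4-yl]acetate
Product: 19 methyl (2R,3R,4S)-3-[(benzyloxy)methyl]-4-(2-methoxy-2-oxoethyl)-2-methyl-3,4-dihydro-2H-pyran-5-carboxylate, via methyl acetal 18 (not isolated)
Conditions: HCl (1.25 M in MeOH), 0 °C → rt; then TsOH·H2O (cat.), toluene, 90 °C
Reagents that add atoms: methanol, CO
Why: Korte rearrangement, in which acid methanolysis opens the formyl lactone by acyl–oxygen cleavage (the C2–O bond and its configuration stay intact), the freed C2 hydroxyl closes onto the formyl carbon as cyclic methyl acetal 18, and acid-catalysed loss of methanol should give the conjugated dihydropyran; the methyl ester arm is invariant in methanol and the benzyl ether is acid-stable.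

Step 11
Reactants: 19 methyl (2R,3R,4S)-3-[(benzyloxy)methyl]-4-(2-methoxy-2-oxoethyl)-2-methyl-3,4-dihydro-2H-pyran-5-carboxylate
Product: 20 2-[(2R,3R,4S)-3-[(benzyloxy)methyl]-5-(methoxycarbonyl)-2-methyl-3,4-dihydro-2H-pyran-4-yl]acetic acid
Conditions: LiOH·H2O (1 equiv), THF/H2O, 0 °C; then 1 M HCl to pH 3
Reagents that add atoms: lithium hydroxide, [Li+].[OH-]
Why: Chemoselective saponification, because the saturated primary acetate ester is far more electrophilic than the C5 ester, a vinylogous carbonate deactivated by donation from O1, so one equivalent of hydroxide at 0 °C should cleave only the arm.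

Step 12
Reactants: 21 hydroxytyrosol
Product: 22 2-[3,4-bis(benzyloxy)phenyl]ethanol
Conditions: BnBr, K2CO3, acetone, reflux, N2
Reagents that add atoms: benzyl bromide, BrCc1ccccc1
Why: Williamson ether synthesis in which carbonate deprotonates only the phenols, so both phenolic oxygens should be benzylated while the aliphatic alcohol stays free.

Step 13
Reactants: 20 2-[(2R,3R,4S)-3-[(benzyloxy)methyl]-5-(methoxycarbonyl)-2-methyl-3,4-dihydro-2H-pyran-4-yl]acetic acid; 22 2-[3,4-bis(benzyloxy)phenyl]ethanol
Product: 23 methyl (2R,3R,4S)-3-[(benzyloxy)methyl]-4-[2-[2-[3,4-bis(benzyloxy)phenyl]ethoxy]-2-oxoethyl]-2-methyl-3,4-dihydro-2H-pyran-5-carboxylate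
Conditions: EDC·HCl, DMAP (cat.), CH2Cl2, 0 °C → rt
Reagents that add atoms: none
Why: Steglich esterification joins the only free carboxylic acid with the only free alcohol under mild carbodiimide/DMAP activation that leaves the enol ether ester and the stereocentres alone.

Step 14
Reactants: 23 methyl (2R,3R,4S)-3-[(benzyloxy)methyl]-4-[2-[2-[3,4-bis(benzyloxy)phenyl]ethoxy]-2-oxoethyl]-2-methyl-3,4-dihydro-2H-pyran-5-carboxylate
Product: 24 methyl (2R,3R,4S)-4-[2-[2-(3,4-dihydroxyphenyl)ethoxy]-2-oxoethyl]-3-(hydroxymethyl)-2-methyl-3,4-dihydro-2H-pyran-5-carboxylate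
Conditions: H2 (1 atm), 10% Pd/C (palladium on carbon), EtOAc, rt
Reagents that add atoms: none
Why: Catalytic hydrogenolysis should cleave the two aryl benzyl ethers and the alkyl benzyl ether under neutral conditions, in which the electron-poor push–pull C5=C6 double bond is expected to resist reduction and the liberated CH2OH is not driven to lactonise onto the neighbouring ester.

Compound list
1 | (1S,4R)-cis-4-acetoxy-2-cyclopenten-1-ol | O[C@@H]1C=C[C@H](OC(C)=O)C1 | starting material
2 | dimethyl malonate | COC(=O)CC(=O)OC | starting material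
3 | sodium dimethyl malonate | [Na+].COC(=O)[CH-]C(=O)OC | intermediate
4 | dimethyl 2-[(1R,4S)-4-hydroxycyclopent-2-en-1-yl]propanedioate | O[C@@H]1C=C[C@H](C(C(=O)OC)C(=O)OC)C1 | intermediate
5 | methyl 2-[(1S,4S)-4-hydroxycyclopent-2-en-1-yl]acetate | O[C@@H]1C=C[C@H](CC(=O)OC)C1 | intermediate
6 | methyl 2-[(1S)-4-oxocyclopent-2-en-1-yl]acetate | O=C1C=C[C@H](CC(=O)OC)C1 | intermediate
7 | (chloromethyl)dimethylphenylsilane | C[Si](C)(CCl)c1ccccc1 | starting material
8 | [(dimethylphenylsilyl)methyl]magnesium chloride | C[Si](C)(C[Mg]Cl)c1ccccc1 | intermediate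
9 | iodomethane | CI | starting material
10 | chloromagnesium enolate, methyl 2-[(1S,2S)-4-[(chloromagnesio)oxy]-2-[(dimethylphenylsilyl)methyl]cyclopent-3-en-1-yl]acetate | Cl[Mg]OC1=C[C@@H](C[Si](C)(C)c2ccccc2)[C@H](CC(=O)OC)C1 | intermediate
11 | methyl 2-[(1S,2S,3R)-2-[(dimethylphenylsilyl)methyl]-3-methyl-4-oxocyclopentyl]acetate (all-trans) | O=C1[C@H](C)[C@@H](C[Si](C)(C)c2ccccc2)[C@H](CC(=O)OC)C1 | intermediate
12 | methyl 2-[(1S,2S,3R)-2-[(fluorodimethylsilyl)methyl]-3-methyl-4-oxocyclopentyl]acetate | O=C1[C@H](C)[C@@H](C[Si](C)(C)F)[C@H](CC(=O)OC)C1 | intermediate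
13 | methyl 2-[(1S,2S,3R)-2-(hydroxymethyl)-3-methyl-4-oxocyclopentyl]acetate | O=C1[C@H](C)[C@@H](CO)[C@H](CC(=O)OC)C1 | intermediate
14 | methyl 2-[(1S,2S,3R)-2-[(benzyloxy)methyl]-3-methyl-4-oxocyclopentyl]acetate | O=C1[C@H](C)[C@@H](COCc2ccccc2)[C@H](CC(=O)OC)C1 | intermediate
15 | methyl 2-[(2R,3R,4R)-3-[(benzyloxy)methyl]-2-methyl-6-oxooxan-4-yl]acetate | O=C1O[C@H](C)[C@@H](COCc2ccccc2)[C@H](CC(=O)OC)C1 | intermediate
16 | lithium enolate of 15, methyl 2-[(2R,3R,4S)-3-[(benzyloxy)methyl]-6-(lithiooxy)-2-methyl-3,4-dihydro-2H-pyran-4-yl]acetate | [Li]OC1=C[C@@H](CC(=O)OC)[C@H](COCc2ccccc2)[C@@H](C)O1 | intermediate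
17 | methyl 2-[(2R,3R,4S)-3-[(benzyloxy)methyl]-5-(hydroxymethylidene)-2-methyl-6-oxooxan-4-yl]acetate (enol tautomer of the α-formyl lactone) | OC=C1C(=O)O[C@H](C)[C@@H](COCc2ccccc2)[C@@H]1CC(=O)OC | intermediate
18 | methyl (2R,3R,4S)-3-[(benzyloxy)methyl]-6-methoxy-4-(2-methoxy-2-oxoethyl)-2-methyloxane-5-carboxylate (target ring numbering; epimers at C5 and C6) | COC1O[C@H](C)[C@@H](COCc2ccccc2)[C@H](CC(=O)OC)C1C(=O)OC | intermediate
19 | methyl (2R,3R,4S)-3-[(benzyloxy)methyl]-4-(2-methoxy-2-oxoethyl)-2-methyl-3,4-dihydro-2H-pyran-5-carboxylate | COC(=O)C1=CO[C@H](C)[C@@H](COCc2ccccc2)[C@@H]1CC(=O)OC | intermediate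
20 | 2-[(2R,3R,4S)-3-[(benzyloxy)methyl]-5-(methoxycarbonyl)-2-methyl-3,4-dihydro-2H-pyran-4-yl]acetic acid | COC(=O)C1=CO[C@H](C)[C@@H](COCc2ccccc2)[C@@H]1CC(=O)O | intermediate
21 | hydroxytyrosol, 4-(2-hydroxyethyl)benzene-1,2-diol | OCCc1ccc(O)c(O)c1 | starting material
22 | 2-[3,4-bis(benzyloxy)phenyl]ethanol | OCCc1ccc(OCc2ccccc2)c(OCc2ccccc2)c1 | intermediate
23 | methyl (2R,3R,4S)-3-[(benzyloxy)methyl]-4-[2-[2-[3,4-bis(benzyloxy)phenyl]ethoxy]-2-oxoethyl]-2-methyl-3,4-dihydro-2H-pyran-5-carboxylate | COC(=O)C1=CO[C@H](C)[C@@H](COCc2ccccc2)[C@@H]1CC(=O)OCCc1ccc(OCc2ccccc2)c(OCc2ccccc2)c1 | intermediate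
24 | methyl (2R,3R,4S)-4-[2-[2-(3,4-dihydroxyphenyl)ethoxy]-2-oxoethyl]-3-(hydroxymethyl)-2-methyl-3,4-dihydro-2H-pyran-5-carboxylate | COC(=O)C1=CO[C@H](C)[C@@H](CO)[C@@H]1CC(=O)OCCc1ccc(O)c(O)c1 | target

Total step count: 14. Longest linear sequence: 12 steps (steps 1, 2, 3, 5, 6, 7, 8, 9, 10, 11, 13 and 14, from compound 1); steps 4 and 12 are side branches.

Steps most likely to fail

Step 5. The magnesium enolate may exchange protons with product or medium before it is methylated, which would cause loss of regiocontrol and over-alkylation, and facial selectivity in the addition may be incomplete. Fallback: setting out from 6, the copper-catalysed addition of 8 is run with Me3SiCl present, so that the enolate is captured at once as the trimethylsilyl enol ether methyl 2-[(1S,2S)-2-[(dimethylphenylsilyl)methyl]-4-[(trimethylsilyl)oxy]cyclopent-3-en-1-yl]acetate F1. This is isolated and then methylated regiospecifically with 9 and anhydrous benzyltrimethylammonium fluoride in THF (fluoride-generated ammonium enolate, which alkylates faster than it equilibrates). The sequence comes back to the route at 11.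

Step 9. Enolisation may occur at the acetate-arm ester instead of the lactone, or an alkoxide may open the lactone so that the two acetate arms on C4 become equivalent; either process would erode the C4 configuration, because the arm that is formylated becomes C5. Fallback: setting out from 15, condensation with tert-butoxybis(dimethylamino)methane in toluene at 80 °C, which engages only the more acidic lactone CH2 and liberates no unhindered alkoxide, should give the aminomethylene lactone methyl 2-[(2R,3R,4S)-3-[(benzyloxy)methyl]-5-[(dimethylamino)methylidene]-2-methyl-6-oxooxan-4-yl]acetate F2. Treating F2 with methanolic HCl and then warm TsOH in toluene, as in step 10, should bring about the same ring transformation and comes back to the route at 19.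

Step 14. The C5=C6 double bond may be saturated in competition, the alkyl benzyl ether may cleave slowly, and prolonged contact with the catalyst may let the freed alcohol lactonise onto the arm ester. Fallback: setting out from 23, all three benzyl ethers are cleaved without hydrogen by BCl3 in the presence of pentamethylbenzene as cation scavenger (CH2Cl2, −78 °C, methanol quench). This Lewis-acid route does not touch the alkene and arrives directly at 24 (no new compound, F0).

Further compounds
F1 | step 5 | methyl 2-[(1S,2S)-2-[(dimethylphenylsilyl)methyl]-4-[(trimethylsilyl)oxy]cyclopent-3-en-1-yl]acetate | C[Si](C)(C)OC1=C[C@@H](C[Si](C)(C)c2ccccc2)[C@H](CC(=O)OC)C1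
F2 | step 9 | methyl 2-[(2R,3R,4S)-3-[(benzyloxy)methyl]-5-[(dimethylamino)methylidene]-2-methyl-6-oxooxan-4-yl]acetate | CN(C)C=C1C(=O)O[C@H](C)[C@@H](COCc2ccccc2)[C@@H]1CC(=O)OC
F0 | step 14 | none | none
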